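In the first minutes of south-east, c(partner) stands at 80.0 mM beside 0.0200 mM of catalyst, held as catalyst intermediate A, and its decay to decomposed reagent takes it at 4.4 h⁻¹, far faster than the 0.240 h⁻¹ at which that catalyst can take it. The next run therefore turns on how partner is dosed.

| flask | substrate | partner | free catalyst | time | remark |
|---|---|---|---|---|---|
| north-east | 20 mM | 4.00 equiv (in portions, 2, over 5.0 h) | 0.1 mol% | 6.0 h | first portion at the start, last at 5.0 h |
| south-east | 20 mM | 4.00 equiv | 0.1 mol% | 6.0 h | everything together at the start |
| west | 20 mM (fed, over 5.0 h) | 4.00 equiv | 0.1 mol% | 6.0 h | all else is in the flask from the start; the feed brings no volume worth counting |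
| south-west | 20 mM | 4.00 equiv (fed, over 5.0 h) | 0.1 mol% | 6.0 h | all else is in the flask from the start; the feed brings no volume worth counting |

    substrate + free catalyst → catalyst intermediate A (k1 = 37000 M⁻¹ h⁻¹)
    partner + catalyst intermediate A → catalyst intermediate B (k2 = 12000 M⁻¹ h⁻¹)
    catalyst intermediate B ⇌ by-product + catalyst intermediate C (K3 = 0.060 M, k3 = 750 h⁻¹)
    catalyst intermediate C → free catalyst + target (k4 = 6300 h⁻¹)
    substrate + by-product → side product (k5 = 30 M⁻¹ h⁻¹)
    partner → decomposed reagent (k6 = 4.4 h⁻¹)

* the flask with the highest amount of side product, in percent of the substrate charged ("all alike" if they lie within 1.5 percentage points) (north-east / south-east / west / south-west / all alike)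
* final side product, as a percentage of the substrate charged, in north-east
* final side product, as a percentage of the substrate charged, in south-east
* final side product, as a percentage of the substrate charged, in west
* final side product, as a percentage of the substrate charged, in south-west

My reckoning starts from the cycle without the partner step. At charged substrate that takes 0.171 min per turn. The saturation level of partner is the c(partner) at which the partner step takes as long as the rest of the cycle: 29.3 mM. A dose c₀ decaying unaided then gives target c(free catalyst, charged)·ln(1 + c₀/saturation level)/(k6 × cycle time). That yields 10.5 % in south-east and a larger 13.8 % in north-east. In south-west the feed holds c(partner) near 3.64 mM, below the saturation level of 29.3 mM, so target reaches 19.4 %, more than in south-east. In west, substrate has reached 0.630 mM after one partner half-life. The same formula at that level gives 1.93 %.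

Each turn of the cycle gives one target and one by-product, so these figures are estimates of the by-product made as well as of the target. By-product goes on to side product in a pseudo-first-order step at 0.600 h⁻¹, with a half-life of 1.2 h. With substrate held at its charge, a steady feed over 5.0 h leaves south-west at 16.0 % by 6.0 h. The next run should feed partner, for target, and expect side product to follow.

The forecast reads 8.8 %, 10 %, 2.6 % and 13.5 % for north-east, south-east, west and south-west, and names south-west. For late by-product it says “too little time left to convert fully”. My south-west figure of 16.0 % stands above its 13.5 %.

The flasks give 8.17 %, 9.51 %, 2.29 % and 13.4 %, and the most is in south-west.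

South-west has not come to rest at 6.00 h. Target stands at 18.5 %, side product at 13.4 %, and by-product still at 1.03 mM, which is 5.17 % of the substrate charged. At 60.0 h target is unchanged at 18.5 %, while side product has climbed to 18.5 %; the saturation level had given 19.4 % of target. By-product is down to 1.38 × 10⁻⁹ mM and substrate to 62.8 %. Ten times the time changes side product, not target.

Dosing south-west over 1.50 h instead puts c(partner) near 12.1 mM, still below the saturation level, so target should reach 15.4 % and side product 14.7 %. The run gives 13.9 % of side product.

The constants used here were set for the occasion; the flask was simulated.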